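Start from a one-step world: starting material becomes target and nothing else, so the amount of target depends on how far one clock has run. Then read the clock from the runs, and bracket green against them.

| flask | starting material | free enzyme | temperature | remark | time |
|---|---|---|---|---|---|
| alpha | 0.070 M | 0.01 mol% | 15 °C | run made earlier |  |
| zeta | 0.11 M | 0.01 mol% | 30 °C | run made earlier |  |
| theta | 0.050 M | 0.02 mol% | 15 °C | run made earlier |  |
| green | 0.050 M | 0.01 mol% | 20 °C |  | 3.0 h |
| ochre | 0.050 M | 0.01 mol% |  | at 20 °C until 2.0 h, from then on at 40 °C | 3.0 h |
| grey | 0.050 M | 0.01 mol% | 40 °C |  | 3.0 h |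

alpha run (percent of the starting material charged)

| time / h | target / % |
|---|---|
| 0.250 | 23.8 |
| 0.417 | 34.9 |
| 0.667 | 45.5 |
| 1.00 | 54.0 |
| 2.00 | 65.8 |
| 3.00 | 68.3 |

zeta run (percent of the starting material charged)

| time / min | target / % |
|---|---|
| 10.0 | 33.1 |
| 15.0 | 43.6 |
| 25.0 | 54.7 |
| 40.0 | 60.6 |
| 80.0 | 64.9 |
| 120 | 65.1 |

theta run (percent of the starting material charged)

| time / h | target / % |
|---|---|
| 0.250 | 25.9 |
| 0.417 | 35.4 |
| 0.833 | 50.6 |
| 1.50 | 60.4 |
| 3.00 | 68.1 |

(scatter of a reading: 0.3 percentage points)



- the flask with the highest amount of target, in percent of the starting material charged ("all alike" if they lie within 1.5 percentage points) (green / ochre / grey / all alike)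
- final target, as a percentage of the starting material charged, in green
- final target, as a percentage of the starting material charged, in ochre
- final target, as a percentage of the starting material charged, in grey

Alpha and theta give nearly the same reading at 0.417 h, 34.9 % and 35.4 %. Take the clock speed as loading times concentration to the power m. Taking those two readings as equal gives m = 2.06. That exponent makes zeta faster than alpha by 2.54, and near equal readings in the two runs stand at times 2.50 apart, so with this exponent the readings of the warmer zeta show no gain in clock speed, and I leave temperature out of my clock.

Now define theta hours: the time at which theta has run as far as a flask has. Green has theta's concentration and half its loading, so its asked time counts as 1.50 h. For an estimated bound from above, read theta there: 60.4 %. For a bound from below, charge green for its extra hours of loss. Theta still lacks 32 percentage points at 3.00 h. Treat that whole gap as loss and spread it evenly, a harsh charge, as theta was still gaining target between its last two readings. That puts my estimated floor for green at 44.4 %. I expect green to lead: my clock gives grey the same theta hours, and grey's bath is hotter.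

The forecast gave 65.5 %, 61.9 % and 61.6 % for green, ochre and grey, with green first, above my bracket for green, on the ground that “The plateaus look like a true equilibrium”.

The flasks give 55.5 % in green, 49.8 % in ochre and 44.2 % in grey, so green leads, and green lies inside the bracket.

    free enzyme → unfolded enzyme (k = 5.90 × 10⁻⁴ min⁻¹, Ea = 202 kJ mol⁻¹)
    starting material + free enzyme → target + free enzyme, rate k2*[starting material]^2.5*[free enzyme]/(1 + ([starting material]/Kh2)^2.5) (0.0850 M, k = 3.41 × 10⁵ L²·⁵ mol⁻²·⁵ min⁻¹, Ea = 8.00 kJ mol⁻¹)
    starting material + target → side product (k = 0.0755 L mol⁻¹ min⁻¹, Ea = 65.0 kJ mol⁻¹)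
    target ⇌ isomer of the product (K = 0.190, k = 0.0148 min⁻¹, Ea = 90.0 kJ mol⁻¹, ΔH = 1.00 kJ mol⁻¹)
    (constants at 40 °C)

Green ends 4.9 points below theta's reading at 1.50 h. My clock gave grey the same 1.50 h of theta hours, but at 3.00 h its starting material stands at 26.9 % against 33.4 % in green, and its target is still lower. The largest single effect is what temperature does to the loss of starting material and target to side product. Grey minus green in target is −11 points as the flasks ran, and −0.76 points with that temperature effect taken away.

The runs are simulated with made-up constants.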